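Remark: atoms carry eudesmane numbers (ring A = C1–C5 and C10, ring B = C5–C10, benzylic carbon C9′). (R)-(+)-α-Terpineol is taken as a commercial chiral-pool material of high enantiomeric purity.

## Analysis of the target

The target is a trans-fused decalin of the eudesmane type. C1 carries a benzylic methine C9′, which also bears an isobutyl group and a 2,4,6-trihydroxy-3,5-diformylphenyl ring. There are six stereocentres: 1S, 4R, 5S, 7S, 10R in the decalin and R at C9′. C10 is quaternary with an axial methyl, and H5 is trans to that methyl. The 2-hydroxypropan-2-yl group on C7 is equatorial and cis to the C10 methyl. The C4 hydroxyl is axial and cis to it, and the C1 substituent is trans to it and therefore axial. The sensitive groups are the two tertiary alcohols, of which the axial C4–OH with its anti-periplanar H5 eliminates easily in acid, and the oxidisable diformylphloroglucinol, whose aldehydes rule out organometallic steps once they are present. The difficulty lies in three places: the quaternary C10 flanked by the stereocentres C1 and C5; the axial C1 substituent, which cannot be reached by equilibration; and C9′, wedged between a hindered ring carbon and a doubly ortho-substituted arene. The strategy rests on ring A. The fusion bond C5–C10 joins a quaternary carbon whose neighbour C1 bears a carbon substituent to a methine whose neighbour C4 is oxygenated, with C2–C3 between them. That is the pattern left by a Diels–Alder reaction between a 2-oxygenated diene C2=C3–C4=C5 and a C10=C1 enoate. The remaining carbons C6–C9 form a four-atom tether whose only stereocentre, C7 with its oxygenated isopropyl group, is that of α-terpineol.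

## Retrosynthetic reasoning

**33 back to 30.** The two aryl–CHO bonds and the two silyl ethers are cut first. Once the aldehydes exist nothing nucleophilic or reducing can be used, so electrophilic formylation of the free triphenol 30 (via 32) is placed at the end and only a fluoride desilylation follows it. The forward step has to formylate both ring positions without ionising the tertiary C–O bonds, which is why these stay silylated.

**30 back to 28.** The isobutyl group is traced to a 2-methylallyl group (29) and this to the methyl ketone 28, cutting one C=C bond to a methylene unit. The gain is that one hydrogenation saturates the alkene and removes the three benzyl ethers.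

**28 back to 22 and 24.** The C9′–aryl bond is cut, leaving enone 22 and an aryl copper reagent from bromide 24. This bond is chosen because the enone side chain on the axial C1 position has one conformation and one open face, so the ring controls C9′. The reverse order, aryl first and carbon nucleophile second, would lead to the C9′ epimer.

**22 back to 19.** The C9′=C10′ double bond is cut by an olefination transform to aldehyde 21, which comes from ester 19 through alcohol 20. The ester carbon of the cycloadduct thus becomes C9′.

**19 back to 17.** The C4–CH3 bond is cut to the ketone 17 (through 18). In the trans-decalone the axial C10 methyl blocks the axial approach to C4, so a methyl organometallic must enter equatorially and leave the hydroxyl axial, as required.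

**17 back to 15, the key disconnection.** The bonds C5–C10 and C1–C2 are cut together, through the silyl enol ether 16, to the acyclic triene 15. Both rings, the quaternary carbon and its two neighbours then come from one cycloaddition. The tether links diene carbon C5 to dienophile carbon C10, the (Z)-enoate fixes C1 against C10, and C7 on the tether selects the face.

**15 back to 10.** The silyl dienol ether is the enol derivative of vinyl ketone 14, and 14 comes from methyl ketone 10 by a one-carbon Mannich methylenation (through 12). A direct olefination of an aldehyde to a 2-silyloxydiene was rejected: α-silyloxy phosphonate anions tend to give acyloin silyl ethers by silyl migration rather than enol ethers.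

**10 back to 6 and 8.** The sp3–sp2 bond C9–C10 is cut to alkyl iodide 6 and the (Z)-iodoenoate 8 (from alkynoate 7). The enoate geometry is then carried in from a stereodefined vinyl iodide. Olefination of a methyl ketone would favour the wrong isomer.

**6 back to 1.** Iodide 6 comes from alcohol 5 and keto aldehyde 4, which is the ozonolysis product of silylated (R)-α-terpineol 2, made from 1. The ring carbons of 1 become C4–C9 and its methyl becomes C3. This mapping needs the (R) enantiomer and uses every carbon of the terpene.

## Alternatives that were turned down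

**Alternative 1: Diels–Alder annulation of ring A onto a carvone-derived diene.**
- Disconnection: C1–C10 and C2–C3 of ring A.
- Forward key step: the semicyclic ethoxydiene A1 (ring B with the C5=C10 double bond and a 1-ethoxyvinyl group on C5) reacts with enone A2 to give the bicyclic enol ether A3, with the isovaleryl group on C1 and the angular methyl in place.
- For: it is the shortest route. Ring B and C7 come intact from carvone, the isobutyl carbons are already attached, and an endo addition would place the C1 acyl group trans to the C10 methyl. On step count it is clearly stronger than the chosen route.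
- Against: C10 is a fully substituted diene terminus whose methyl is the inside substituent, so the s-cis conformer is strained and the intermolecular bond to the quaternary carbon will be slow. Lewis acid acceleration does not go with the enol ether. The diene face is distinguished only by the remote C7 group, and endo or exo is not enforced. C9′ would then have to be made from the C1 ketone by aryl addition and removal of a tertiary benzylic oxygen, with no control and with acid close to the tertiary alcohols.
- Comparison: the chosen route pays several extra steps. In return intramolecularity forces the hindered bond, a chair-folded tether relays C7 to C5 and C10, and C9′ is set by a conjugate addition.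

**Alternative 2: Danheiser benzannulation building the phloroglucinol ring around C9′.**
- Disconnection: three bonds of the arene (C1′–C2′, C2′–C3′, C5′–C6′).
- Forward key step: heating siloxyalkyne A4 with cyclobutenone A5 gives a vinylketene, then [2+2] addition, four-electron ring opening and six-electron closure lead to phenol A6.
- For: it avoids joining two hindered partners at C9′, delivers three differentiated phenol oxygens and runs under neutral thermal conditions that silyl ethers tolerate. On these points it is stronger than the aryl cuprate step of the chosen route.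
- Against: it is an endgame tactic and leaves the decalin with its quaternary carbon unsolved. C9′ must already be set on an alkyne-bearing chain, and A4 needs ynolate chemistry with strong base beside that centre. A 3-alkoxycyclobutenone is a sluggish vinylketene source. Both formyl groups are still missing.
- Comparison: it spends many steps on advanced material to make a ring that is available as a commercial building block. The chosen key step addresses the harder problem of C10 and the ring fusion.

**Alternative 3: conjugate methylation and Michael ring closure building ring B.**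
- Disconnection: C10–CH3 and C5–C6.
- Forward key step: a methyl cuprate adds to C10 of cyclohexenone A7 anti to the C1 substituent, and the enolate carbon C5 adds to the tethered acrylate CH2 (C6) to give trans-decal-4-one A8.
- For: it runs at low temperature. The C1/C10 trans relation comes from anti addition and needs no alkene geometry. The C4 ketone appears directly, and one methyl organometallic could later make both tertiary alcohols. On these points it is as strong as or stronger than the chosen route.
- Against: the unhindered acrylate is a better acceptor for the cuprate than the β,β-disubstituted enone, so chemoselectivity runs against the planned order. The ring closure is a six-membered endo Michael addition next to the new quaternary centre. C7 is set only by equilibration. A7 must be made enantiopure with C1 in place and has no chiral-pool source as direct as terpineol.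
- Comparison: the chosen cycloaddition forms both bonds in one concerted event from a precursor whose single stereocentre is bought.

Key step: step 10

## Route

Step 1
Reactants: 1 (R)-(+)-α-terpineol
Product: 2 triethyl{2-[(1R)-4-methylcyclohex-3-en-1-yl]propan-2-yloxy}silane
Conditions: TESOTf, 2,6-lutidine, CH2Cl2, 0 °C
Reagents that add atoms: triethylsilyl trifluoromethanesulfonate, CC[Si](CC)(CC)OS(=O)(=O)C(F)(F)F
Why: Silylation of a tertiary alcohol with a silyl triflate and a hindered base; the free hydroxyl would otherwise close a lactol on the aldehyde made in step 2, and the stereocentre is not touched.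

Step 2
Reactants: 2 triethyl{2-[(1R)-4-methylcyclohex-3-en-1-yl]propan-2-yloxy}silane
Product: 4 (3R)-6-oxo-3-[2-(triethylsilyloxy)propan-2-yl]heptanal, via methoxy hydroperoxide 3 (not isolated)
Conditions: O3, CH2Cl2/MeOH, NaHCO3, −78 °C; then Me2S, −78 °C to rt
Reagents that add atoms: ozone, [O-][O+]=O
Why: Criegee ozonolysis of the trisubstituted ring alkene; the ketone oxide is trapped by methanol and the hydroperoxide is reduced by the sulfide, which should give the methyl ketone (C4, C3) and the aldehyde (C9) while the silyl ether and C7 stay untouched.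

Step 3
Reactants: 4 (3R)-6-oxo-3-[2-(triethylsilyloxy)propan-2-yl]heptanal
Product: 5 (5R)-7-hydroxy-5-[2-(triethylsilyloxy)propan-2-yl]heptan-2-one
Conditions: NaBH4, CH2Cl2/EtOH (7:3), −78 °C
Reagents that add atoms: none
Why: Chemoselective borohydride reduction; at low temperature in this solvent mixture an aldehyde is reduced much faster than a methyl ketone, so only C9 should be reduced.

Step 4
Reactants: 5 (5R)-7-hydroxy-5-[2-(triethylsilyloxy)propan-2-yl]heptan-2-one
Product: 6 (5R)-7-iodo-5-[2-(triethylsilyloxy)propan-2-yl]heptan-2-one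
Conditions: I2, PPh3, imidazole, CH2Cl2, 0 °C to rt
Reagents that add atoms: iodine, II
Why: Appel-type iodination of a primary alcohol under buffered conditions that a tertiary silyl ether and a ketone tolerate.

Step 5
Reactants: 7 methyl but-2-ynoate
Product: 8 methyl (2Z)-3-iodobut-2-enoate
Conditions: NaI, AcOH, 115 °C
Reagents that add atoms: sodium iodide, [Na+].[I-]
Why: Hydroiodination of an alkynoate by conjugate addition of iodide and protonation, which is known to give the (Z)-3-iodoenoate with iodine and ester cis.

Step 6
Reactants: 6 (5R)-7-iodo-5-[2-(triethylsilyloxy)propan-2-yl]heptan-2-one; 8 methyl (2Z)-3-iodobut-2-enoate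
Product: 10 methyl (2Z,6S)-3-methyl-9-oxo-6-[2-(triethylsilyloxy)propan-2-yl]dec-2-enoate, via alkylzinc iodide 9 (not isolated)
Conditions: Zn dust (activated with BrCH2CH2Br and TMSCl), DMA, 40 °C; then 8, Pd(PPh3)4 (5 mol %), THF, rt
Reagents that add atoms: none
Why: Negishi coupling of a primary alkylzinc iodide, which tolerates the ketone, with a vinyl iodide; oxidative addition and reductive elimination retain the alkene geometry, so C9 should end up cis to the ester and the C10 methyl trans to it.

Step 7
Reactants: 10 methyl (2Z,6S)-3-methyl-9-oxo-6-[2-(triethylsilyloxy)propan-2-yl]dec-2-enoate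
Product: 12 methyl (2Z,6S)-11-(dimethylamino)-3-methyl-9-oxo-6-[2-(triethylsilyloxy)propan-2-yl]undec-2-enoate, via lithium enolate 11 (not isolated)
Conditions: LDA, THF, −78 °C; then CH2=NMe2+ I−, −78 °C to rt
Reagents that add atoms: N,N-dimethylmethyleneiminium iodide (Eschenmoser's salt), C=[N+](C)C.[I-]
Why: Kinetic deprotonation of a methyl ketone at the methyl group followed by a Mannich reaction with the preformed iminium salt; the ketone is far more acidic than the γ-positions of the β,β-disubstituted enoate, which should stay untouched.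

Step 8
Reactants: 12 methyl (2Z,6S)-11-(dimethylamino)-3-methyl-9-oxo-6-[2-(triethylsilyloxy)propan-2-yl]undec-2-enoate
Product: 14 methyl (2Z,6S)-3-methyl-9-oxo-6-[2-(triethylsilyloxy)propan-2-yl]undeca-2,10-dienoate, via trimethylammonium iodide 13 (not isolated)
Conditions: MeI, CH2Cl2, rt; then aq NaHCO3, rt
Reagents that add atoms: none
Why: Quaternisation of the Mannich base and E1cB elimination of trimethylamine, the standard way to a vinyl ketone; the enone is used at once in step 9.

Step 9
Reactants: 14 methyl (2Z,6S)-3-methyl-9-oxo-6-[2-(triethylsilyloxy)propan-2-yl]undeca-2,10-dienoate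
Product: 15 methyl (2Z,6S,8Z)-9-(tert-butyldimethylsilyloxy)-3-methyl-6-[2-(triethylsilyloxy)propan-2-yl]undeca-2,8,10-trienoate
Conditions: TBSOTf, Et3N, CH2Cl2, −78 to 0 °C
Reagents that add atoms: tert-butyldimethylsilyl trifluoromethanesulfonate, CC(C)(C)[Si](C)(C)OS(=O)(=O)C(F)(F)F
Why: Soft enolisation of the vinyl ketone toward its only enolisable carbon C5 gives the 2-silyloxydiene; silyl triflate and amine normally give the (Z)-enol ether, which places the tether on the outside of the diene, and the ester is not enolised under these conditions.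

Step 10
Reactants: 15 methyl (2Z,6S,8Z)-9-(tert-butyldimethylsilyloxy)-3-methyl-6-[2-(triethylsilyloxy)propan-2-yl]undeca-2,8,10-trienoate
Product: 16 methyl (1R,4aS,6S,8aS)-4-(tert-butyldimethylsilyloxy)-8a-methyl-6-[2-(triethylsilyloxy)propan-2-yl]-1,2,4a,5,6,7,8,8a-octahydronaphthalene-1-carboxylate
Conditions: toluene (0.01 M), BHT, base-washed sealed tube, 190 °C
Reagents that add atoms: none
Why: Thermal intramolecular Diels–Alder reaction of a 1,7,9-decatriene, the known behaviour of tethered 2-silyloxydienes with terminally activated dienophiles; the silyloxy group raises the diene HOMO with its larger coefficient at C5, which meets the β-carbon C10 of the enoate, so the tether-imposed regiochemistry is also the electronically matched one. Ring A closes by the [4+2] cycloaddition itself (bonds C5–C10 and C1–C2), and ring B closes through the C5–C10 bond with the tether C6–C9 folded as a chair (fused, type 1 mode). C10 and C5 are set by the diene face that the dienophile reaches when the bulky C7 group sits equatorial on that chair, which puts the C10 methyl cis to the C7 side chain. The trans ring fusion needs the tether-exo, ester-exo transition state, in which the small C10 methyl takes the endo position; the chair tether favours it, and so should the silyloxy group on C4, which lies cis to C6 and is expected to penalise the folded cis-fused arrangement, a steric directing effect known for substituents at this diene position. C1 follows from the (Z) geometry of the enoate by suprafacial addition, so the ester ends up trans to the C10 methyl, that is axial. The step therefore needs control of ring fusion and diene face, secured by the equatorial C7 group and the C4 silyloxy group, while C1 is secured by alkene geometry alone. BHT and base-washed glass are meant to keep the silyl dienol ether and the (Z)-enoate intact at the temperature the trisubstituted dienophile requires.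

Step 11
Reactants: 16 methyl (1R,4aS,6S,8aS)-4-(tert-butyldimethylsilyloxy)-8a-methyl-6-[2-(triethylsilyloxy)propan-2-yl]-1,2,4a,5,6,7,8,8a-octahydronaphthalene-1-carboxylate
Product: 17 methyl (1R,4aS,6S,8aS)-8a-methyl-4-oxo-6-[2-(triethylsilyloxy)propan-2-yl]decahydronaphthalene-1-carboxylate
Conditions: TBAF, AcOH (1:1), THF, 0 °C
Reagents that add atoms: none
Why: Buffered fluoride cleavage of the silyl enol ether, which is far faster than cleavage of the hindered tertiary alkyl silyl ether; protonation occurs at C3, so C5 keeps the configuration set in step 10, and the buffer prevents enolisation toward C5.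

Step 12
Reactants: 17 methyl (1R,4aS,6S,8aS)-8a-methyl-4-oxo-6-[2-(triethylsilyloxy)propan-2-yl]decahydronaphthalene-1-carboxylate
Product: 18 methyl (1R,4R,4aS,6S,8aS)-4-hydroxy-4,8a-dimethyl-6-[2-(triethylsilyloxy)propan-2-yl]decahydronaphthalene-1-carboxylate
Conditions: MeMgBr, CeCl3, THF, −78 °C
Reagents that add atoms: methylmagnesium bromide, C[Mg]Br
Why: Organocerium-mediated 1,2-addition to the ketone, which should leave the hindered ester alone and suppress enolisation; the axial C10 methyl blocks the axial trajectory at C4 as in 3,3,5-trimethylcyclohexanone, so the methyl enters equatorially and the new hydroxyl is axial, cis to the C10 methyl (4R).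

Step 13
Reactants: 18 methyl (1R,4R,4aS,6S,8aS)-4-hydroxy-4,8a-dimethyl-6-[2-(triethylsilyloxy)propan-2-yl]decahydronaphthalene-1-carboxylate
Product: 19 methyl (1R,4R,4aS,6S,8aS)-4,8a-dimethyl-4-(triethylsilyloxy)-6-[2-(triethylsilyloxy)propan-2-yl]decahydronaphthalene-1-carboxylate
Conditions: TESOTf, 2,6-lutidine, CH2Cl2, 0 °C to rt
Reagents that add atoms: triethylsilyl trifluoromethanesulfonate, CC[Si](CC)(CC)OS(=O)(=O)C(F)(F)F
Why: Silyl triflate silylation of a hindered tertiary alcohol; the ether keeps the acidic proton away from the cuprate in step 18 and lowers the tendency of C4 to ionise in step 21.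

Step 14
Reactants: 19 methyl (1R,4R,4aS,6S,8aS)-4,8a-dimethyl-4-(triethylsilyloxy)-6-[2-(triethylsilyloxy)propan-2-yl]decahydronaphthalene-1-carboxylate
Product: 20 [(1R,4R,4aS,6S,8aR)-4,8a-dimethyl-4-(triethylsilyloxy)-6-[2-(triethylsilyloxy)propan-2-yl]decahydronaphthalen-1-yl]methanol
Conditions: LiAlH4, THF, 0 °C
Reagents that add atoms: none
Why: Hydride reduction of the ester to the primary alcohol; silyl ethers are stable and C1 is not enolised under these conditions.

Step 15
Reactants: 20 [(1R,4R,4aS,6S,8aR)-4,8a-dimethyl-4-(triethylsilyloxy)-6-[2-(triethylsilyloxy)propan-2-yl]decahydronaphthalen-1-yl]methanol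
Product: 21 (1R,4R,4aS,6S,8aS)-4,8a-dimethyl-4-(triethylsilyloxy)-6-[2-(triethylsilyloxy)propan-2-yl]decahydronaphthalene-1-carbaldehyde
Conditions: Dess–Martin periodinane, NaHCO3, CH2Cl2, rt
Reagents that add atoms: none
Why: Buffered Dess–Martin oxidation of a primary alcohol to the aldehyde under near-neutral conditions, chosen so that the axial, epimerisable C1 centre is not disturbed.

Step 16
Reactants: 21 (1R,4R,4aS,6S,8aS)-4,8a-dimethyl-4-(triethylsilyloxy)-6-[2-(triethylsilyloxy)propan-2-yl]decahydronaphthalene-1-carbaldehyde
Product: 22 (3E)-4-[(1S,4R,4aS,6S,8aR)-4,8a-dimethyl-4-(triethylsilyloxy)-6-[2-(triethylsilyloxy)propan-2-yl]decahydronaphthalen-1-yl]but-3-en-2-one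
Conditions: (MeO)2P(O)CH2C(O)Me, Ba(OH)2, THF/H2O (40:1), rt
Reagents that add atoms: dimethyl (2-oxopropyl)phosphonate, COP(=O)(OC)CC(C)=O
Why: Horner–Wadsworth–Emmons olefination with a β-ketophosphonate under mild barium hydroxide conditions, which suit hindered and base-sensitive aldehydes and should give the (E)-enone without epimerising C1.

Step 17
Reactants: 23 1,3,5-tris(benzyloxy)benzene
Product: 24 2-bromo-1,3,5-tris(benzyloxy)benzene
Conditions: NBS, CH2Cl2, −78 to 0 °C
Reagents that add atoms: N-bromosuccinimide, O=C1CCC(=O)N1Br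
Why: Electrophilic monobromination of a very electron-rich arene with one equivalent of N-bromosuccinimide; the three ring positions are equivalent.

Step 18
Reactants: 22 (3E)-4-[(1S,4R,4aS,6S,8aR)-4,8a-dimethyl-4-(triethylsilyloxy)-6-[2-(triethylsilyloxy)propan-2-yl]decahydronaphthalen-1-yl]but-3-en-2-one; 24 2-bromo-1,3,5-tris(benzyloxy)benzene
Product: 28 (4R)-4-[(1S,4R,4aS,6S,8aR)-4,8a-dimethyl-4-(triethylsilyloxy)-6-[2-(triethylsilyloxy)propan-2-yl]decahydronaphthalen-1-yl]-4-[2,4,6-tris(benzyloxy)phenyl]butan-2-one, via aryllithium 25 (not isolated), via lithium diarylcuprate 26 (not isolated), via trimethylsilyl enol ether 27 (not isolated)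
Conditions: 24, n-BuLi, THF, −78 °C; CuBr·SMe2 (0.5 equiv), −78 to −40 °C; then 22, TMSCl, −78 to −20 °C; then K2CO3, MeOH, 0 °C
Reagents that add atoms: none
Why: Bromine–lithium exchange, formation of a lithium diarylcuprate and silyl-chloride-accelerated conjugate addition, the reaction type by which 2,6-dialkoxyaryl cuprates add to enones. The axial enone chain should sit with C10′ pointing away from ring A (C1–H eclipsing the alkene), and the face turned to C9 is blocked by the axial hydrogen on C9. The aryl group is therefore expected from the C2 side, which gives the (R) configuration at C9′.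

Step 19
Reactants: 28 (4R)-4-[(1S,4R,4aS,6S,8aR)-4,8a-dimethyl-4-(triethylsilyloxy)-6-[2-(triethylsilyloxy)propan-2-yl]decahydronaphthalen-1-yl]-4-[2,4,6-tris(benzyloxy)phenyl]butan-2-one
Product: 29 2-[(1R)-1-[(1S,4R,4aS,6S,8aR)-4,8a-dimethyl-4-(triethylsilyloxy)-6-[2-(triethylsilyloxy)propan-2-yl]decahydronaphthalen-1-yl]-3-methylbut-3-en-1-yl]-1,3,5-tris(benzyloxy)benzene
Conditions: Ph3PCH3Br, KOt-Bu, THF, 0 °C to rt
Reagents that add atoms: methyltriphenylphosphonium bromide, C[P+](c1ccccc1)(c1ccccc1)c1ccccc1.[Br-]
Why: Wittig methylenation of a methyl ketone; C9′ is β to the carbonyl and has no acidic hydrogen, so it cannot be epimerised by the ylide.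

Step 20
Reactants: 29 2-[(1R)-1-[(1S,4R,4aS,6S,8aR)-4,8a-dimethyl-4-(triethylsilyloxy)-6-[2-(triethylsilyloxy)propan-2-yl]decahydronaphthalen-1-yl]-3-methylbut-3-en-1-yl]-1,3,5-tris(benzyloxy)benzene
Product: 30 2-[(1R)-1-[(1S,4R,4aS,6S,8aR)-4,8a-dimethyl-4-(triethylsilyloxy)-6-[2-(triethylsilyloxy)propan-2-yl]decahydronaphthalen-1-yl]-3-methylbutyl]benzene-1,3,5-triol
Conditions: H2 (1 atm), Pd/C, EtOAc, rt
Reagents that add atoms: none
Why: Heterogeneous hydrogenation saturates the 1,1-disubstituted alkene to the isobutyl group and hydrogenolyses the three aryl benzyl ethers in one operation; silyl ethers are stable in ethyl acetate, and the air-sensitive triphenol is used directly.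

Step 21
Reactants: 30 2-[(1R)-1-[(1S,4R,4aS,6S,8aR)-4,8a-dimethyl-4-(triethylsilyloxy)-6-[2-(triethylsilyloxy)propan-2-yl]decahydronaphthalen-1-yl]-3-methylbutyl]benzene-1,3,5-triol
Product: 32 5-[(1R)-1-[(1S,4R,4aS,6S,8aR)-4,8a-dimethyl-4-(triethylsilyloxy)-6-[2-(triethylsilyloxy)propan-2-yl]decahydronaphthalen-1-yl]-3-methylbutyl]-2,4,6-trihydroxybenzene-1,3-dicarbaldehyde, via bis-iminium salt 31 (not isolated)
Conditions: POCl3, DMF, EtOAc, 0 °C to rt; then H2O, NaOAc, 50 °C
Reagents that add atoms: N,N-dimethylformamide, CN(C)C=O; water, O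
Why: Vilsmeier–Haack formylation, the usual way to 2,4-diformylphloroglucinols; both free ring positions are flanked by two hydroxyls and are far more nucleophilic than the hindered tertiary silyl ethers, and the buffered hydrolysis releases the two aldehydes.

Step 22
Reactants: 32 5-[(1R)-1-[(1S,4R,4aS,6S,8aR)-4,8a-dimethyl-4-(triethylsilyloxy)-6-[2-(triethylsilyloxy)propan-2-yl]decahydronaphthalen-1-yl]-3-methylbutyl]-2,4,6-trihydroxybenzene-1,3-dicarbaldehyde
Product: 33 5-[(1R)-1-[(1S,4R,4aS,6S,8aR)-4-hydroxy-6-(2-hydroxypropan-2-yl)-4,8a-dimethyldecahydronaphthalen-1-yl]-3-methylbutyl]-2,4,6-trihydroxybenzene-1,3-dicarbaldehyde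
Conditions: HF·pyridine, pyridine, THF, 0 °C to rt
Reagents that add atoms: none
Why: Fluoride cleavage of the two tertiary triethylsilyl ethers under buffered, weakly acidic conditions that should neither ionise the tertiary alcohols nor affect the aldehydes.

## Compound list

1 | (R)-(+)-α-terpineol | CC1=CC[C@H](C(C)(C)O)CC1 | starting material
2 | triethyl{2-[(1R)-4-methylcyclohex-3-en-1-yl]propan-2-yloxy}silane | CC1=CC[C@H](C(C)(C)O[Si](CC)(CC)CC)CC1 | intermediate
3 | (3R)-6-hydroperoxy-6-methoxy-3-[2-(triethylsilyloxy)propan-2-yl]heptanal (both C6 epimers) | CC(OC)(OO)CC[C@@H](C(C)(C)O[Si](CC)(CC)CC)CC=O | intermediate (not isolated)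
4 | (3R)-6-oxo-3-[2-(triethylsilyloxy)propan-2-yl]heptanal | CC(=O)CC[C@@H](C(C)(C)O[Si](CC)(CC)CC)CC=O | intermediate
5 | (5R)-7-hydroxy-5-[2-(triethylsilyloxy)propan-2-yl]heptan-2-one | CC(=O)CC[C@@H](C(C)(C)O[Si](CC)(CC)CC)CCO | intermediate
6 | (5R)-7-iodo-5-[2-(triethylsilyloxy)propan-2-yl]heptan-2-one | CC(=O)CC[C@@H](C(C)(C)O[Si](CC)(CC)CC)CCI | intermediate
7 | methyl but-2-ynoate | CC#CC(=O)OC | starting material
8 | methyl (2Z)-3-iodobut-2-enoate | COC(=O)/C=C(/C)I | intermediate
9 | [(3R)-6-oxo-3-[2-(triethylsilyloxy)propan-2-yl]heptyl]zinc iodide | CC(=O)CC[C@@H](C(C)(C)O[Si](CC)(CC)CC)CC[Zn]I | intermediate (not isolated)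
10 | methyl (2Z,6S)-3-methyl-9-oxo-6-[2-(triethylsilyloxy)propan-2-yl]dec-2-enoate | CC(=O)CC[C@@H](C(C)(C)O[Si](CC)(CC)CC)CC/C(C)=C\C(=O)OC | intermediate
11 | terminal (kinetic) lithium enolate of 10 | [Li]OC(=C)CC[C@@H](C(C)(C)O[Si](CC)(CC)CC)CC/C(C)=C\C(=O)OC | intermediate (not isolated)
12 | methyl (2Z,6S)-11-(dimethylamino)-3-methyl-9-oxo-6-[2-(triethylsilyloxy)propan-2-yl]undec-2-enoate | CN(C)CCC(=O)CC[C@@H](C(C)(C)O[Si](CC)(CC)CC)CC/C(C)=C\C(=O)OC | intermediate
13 | N,N,N-trimethylammonium iodide of 12 | C[N+](C)(C)CCC(=O)CC[C@@H](C(C)(C)O[Si](CC)(CC)CC)CC/C(C)=C\C(=O)OC.[I-] | intermediate (not isolated)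
14 | methyl (2Z,6S)-3-methyl-9-oxo-6-[2-(triethylsilyloxy)propan-2-yl]undeca-2,10-dienoate | C=CC(=O)CC[C@@H](C(C)(C)O[Si](CC)(CC)CC)CC/C(C)=C\C(=O)OC | intermediate
15 | methyl (2Z,6S,8Z)-9-(tert-butyldimethylsilyloxy)-3-methyl-6-[2-(triethylsilyloxy)propan-2-yl]undeca-2,8,10-trienoate | C=C/C(O[Si](C)(C)C(C)(C)C)=C/C[C@@H](C(C)(C)O[Si](CC)(CC)CC)CC/C(C)=C\C(=O)OC | intermediate
16 | methyl (1R,4aS,6S,8aS)-4-(tert-butyldimethylsilyloxy)-8a-methyl-6-[2-(triethylsilyloxy)propan-2-yl]-1,2,4a,5,6,7,8,8a-octahydronaphthalene-1-carboxylate (trans-fused; ester trans to the angular methyl) | COC(=O)[C@@H]1CC=C(O[Si](C)(C)C(C)(C)C)[C@H]2C[C@@H](C(C)(C)O[Si](CC)(CC)CC)CC[C@]12C | intermediate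
17 | methyl (1R,4aS,6S,8aS)-8a-methyl-4-oxo-6-[2-(triethylsilyloxy)propan-2-yl]decahydronaphthalene-1-carboxylate | COC(=O)[C@@H]1CCC(=O)[C@H]2C[C@@H](C(C)(C)O[Si](CC)(CC)CC)CC[C@]12C | intermediate
18 | methyl (1R,4R,4aS,6S,8aS)-4-hydroxy-4,8a-dimethyl-6-[2-(triethylsilyloxy)propan-2-yl]decahydronaphthalene-1-carboxylate | COC(=O)[C@@H]1CC[C@@](C)(O)[C@H]2C[C@@H](C(C)(C)O[Si](CC)(CC)CC)CC[C@]12C | intermediate
19 | methyl (1R,4R,4aS,6S,8aS)-4,8a-dimethyl-4-(triethylsilyloxy)-6-[2-(triethylsilyloxy)propan-2-yl]decahydronaphthalene-1-carboxylate | COC(=O)[C@@H]1CC[C@@](C)(O[Si](CC)(CC)CC)[C@H]2C[C@@H](C(C)(C)O[Si](CC)(CC)CC)CC[C@]12C | intermediate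
20 | [(1R,4R,4aS,6S,8aR)-4,8a-dimethyl-4-(triethylsilyloxy)-6-[2-(triethylsilyloxy)propan-2-yl]decahydronaphthalen-1-yl]methanol | OC[C@@H]1CC[C@@](C)(O[Si](CC)(CC)CC)[C@H]2C[C@@H](C(C)(C)O[Si](CC)(CC)CC)CC[C@]12C | intermediate
21 | (1R,4R,4aS,6S,8aS)-4,8a-dimethyl-4-(triethylsilyloxy)-6-[2-(triethylsilyloxy)propan-2-yl]decahydronaphthalene-1-carbaldehyde | O=C[C@@H]1CC[C@@](C)(O[Si](CC)(CC)CC)[C@H]2C[C@@H](C(C)(C)O[Si](CC)(CC)CC)CC[C@]12C | intermediate
22 | (3E)-4-[(1S,4R,4aS,6S,8aR)-4,8a-dimethyl-4-(triethylsilyloxy)-6-[2-(triethylsilyloxy)propan-2-yl]decahydronaphthalen-1-yl]but-3-en-2-one | CC(=O)/C=C/[C@@H]1CC[C@@](C)(O[Si](CC)(CC)CC)[C@H]2C[C@@H](C(C)(C)O[Si](CC)(CC)CC)CC[C@]12C | intermediate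
23 | 1,3,5-tris(benzyloxy)benzene | c1c(OCc2ccccc2)cc(OCc2ccccc2)cc1OCc1ccccc1 | starting material
24 | 2-bromo-1,3,5-tris(benzyloxy)benzene | Brc1c(OCc2ccccc2)cc(OCc2ccccc2)cc1OCc1ccccc1 | intermediate
25 | 2,4,6-tris(benzyloxy)phenyllithium | [Li]c1c(OCc2ccccc2)cc(OCc2ccccc2)cc1OCc1ccccc1 | intermediate (not isolated)
26 | lithium bis[2,4,6-tris(benzyloxy)phenyl]cuprate | [Li+].[Cu-](c1c(OCc2ccccc2)cc(OCc2ccccc2)cc1OCc1ccccc1)c1c(OCc2ccccc2)cc(OCc2ccccc2)cc1OCc1ccccc1 | intermediate (not isolated)
27 | trimethylsilyl enol ether of 28 (alkene geometry not defined) | CC(O[Si](C)(C)C)=C[C@@H](c3c(OCc4ccccc4)cc(OCc4ccccc4)cc3OCc3ccccc3)[C@@H]1CC[C@@](C)(O[Si](CC)(CC)CC)[C@H]2C[C@@H](C(C)(C)O[Si](CC)(CC)CC)CC[C@]12C | intermediate (not isolated)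
28 | (4R)-4-[(1S,4R,4aS,6S,8aR)-4,8a-dimethyl-4-(triethylsilyloxy)-6-[2-(triethylsilyloxy)propan-2-yl]decahydronaphthalen-1-yl]-4-[2,4,6-tris(benzyloxy)phenyl]butan-2-one | CC(=O)C[C@@H](c3c(OCc4ccccc4)cc(OCc4ccccc4)cc3OCc3ccccc3)[C@@H]1CC[C@@](C)(O[Si](CC)(CC)CC)[C@H]2C[C@@H](C(C)(C)O[Si](CC)(CC)CC)CC[C@]12C | intermediate
29 | 2-[(1R)-1-[(1S,4R,4aS,6S,8aR)-4,8a-dimethyl-4-(triethylsilyloxy)-6-[2-(triethylsilyloxy)propan-2-yl]decahydronaphthalen-1-yl]-3-methylbut-3-en-1-yl]-1,3,5-tris(benzyloxy)benzene | CC(=C)C[C@@H](c3c(OCc4ccccc4)cc(OCc4ccccc4)cc3OCc3ccccc3)[C@@H]1CC[C@@](C)(O[Si](CC)(CC)CC)[C@H]2C[C@@H](C(C)(C)O[Si](CC)(CC)CC)CC[C@]12C | intermediate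
30 | 2-[(1R)-1-[(1S,4R,4aS,6S,8aR)-4,8a-dimethyl-4-(triethylsilyloxy)-6-[2-(triethylsilyloxy)propan-2-yl]decahydronaphthalen-1-yl]-3-methylbutyl]benzene-1,3,5-triol | CC(C)C[C@@H](c3c(O)cc(O)cc3O)[C@@H]1CC[C@@](C)(O[Si](CC)(CC)CC)[C@H]2C[C@@H](C(C)(C)O[Si](CC)(CC)CC)CC[C@]12C | intermediate
31 | bis(N,N-dimethyliminium) dichloride of 32 | CC(C)C[C@@H](c3c(O)c(C=[N+](C)C)c(O)c(C=[N+](C)C)c3O)[C@@H]1CC[C@@](C)(O[Si](CC)(CC)CC)[C@H]2C[C@@H](C(C)(C)O[Si](CC)(CC)CC)CC[C@]12C.[Cl-].[Cl-] | intermediate (not isolated)
32 | 5-[(1R)-1-[(1S,4R,4aS,6S,8aR)-4,8a-dimethyl-4-(triethylsilyloxy)-6-[2-(triethylsilyloxy)propan-2-yl]decahydronaphthalen-1-yl]-3-methylbutyl]-2,4,6-trihydroxybenzene-1,3-dicarbaldehyde | CC(C)C[C@@H](c3c(O)c(C=O)c(O)c(C=O)c3O)[C@@H]1CC[C@@](C)(O[Si](CC)(CC)CC)[C@H]2C[C@@H](C(C)(C)O[Si](CC)(CC)CC)CC[C@]12C | intermediate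
33 | 5-[(1R)-1-[(1S,4R,4aS,6S,8aR)-4-hydroxy-6-(2-hydroxypropan-2-yl)-4,8a-dimethyldecahydronaphthalen-1-yl]-3-methylbutyl]-2,4,6-trihydroxybenzene-1,3-dicarbaldehyde | CC(C)C[C@@H](c1c(O)c(C=O)c(O)c(C=O)c1O)[C@@H]1CC[C@@](C)(O)[C@H]2C[C@@H](C(C)(C)O)CC[C@]12C | target

## Step count and least certain steps

Total step count: 22. Longest linear sequence: 20 steps (steps 1–4, 6–16 and 18–22); steps 5 and 17 are one-step side branches.

**Step 10 (key step).** The ring fusion may be controlled incompletely: the (Z)-enoate can also react through the tether-endo, ester-endo arrangement, which gives a cis-fused adduct. In addition the trisubstituted dienophile reacts slowly, so long heating may erode the silyl dienol ether. The fallback replaces kinetic control of C5 by thermodynamic control. Setting out from 15, the cycloadduct mixture containing the cis-fused C5 epimer, methyl (1R,4aR,6S,8aS)-4-(tert-butyldimethylsilyloxy)-8a-methyl-6-[2-(triethylsilyloxy)propan-2-yl]-1,2,4a,5,6,7,8,8a-octahydronaphthalene-1-carboxylate F1, is desilylated as in step 11 to the cis-decalone, methyl (1R,4aR,6S,8aS)-8a-methyl-4-oxo-6-[2-(triethylsilyloxy)propan-2-yl]decahydronaphthalene-1-carboxylate F2. F2 is equilibrated through its C4 enolate (K2CO3, MeOH, rt). The trans-fused ketone avoids the extra gauche interactions of the cis-decalin and is expected to be favoured, though not overwhelmingly; it is separated and the cis material resubmitted. The route is rejoined at 17. This corrects only the C5 epimer; an adduct with the opposite configuration at C10 would have to be removed.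

**Step 18.** Transfer of the doubly ortho-substituted aryl group to a β-carbon attached to the axial, neopentyl-like C1 may be too slow, so that enone is recovered or reduced. Incomplete face selectivity is the second concern. The fallback changes the nucleophile from an organocopper reagent to the arene itself. Setting out from 22, a Friedel–Crafts-type conjugate addition of 23 with catalytic Sc(OTf)3 in CH2Cl2 should give 28 directly, where the route is rejoined. The same conformational argument applies to the face of attack. This fallback makes no new compound (F0).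

**Step 21.** The hydrogen chloride released may strip the tertiary silyl ethers and lead to ionisation and elimination at C4, or the Vilsmeier reagent may attack oxygen. The fallback installs the formyl groups before the phenols are freed and without acid. Setting out from 29, ortho-lithiation between two benzyloxy groups (n-BuLi, TMEDA, THF, −20 to 0 °C) and quenching with DMF should give the monoaldehyde, 2,4,6-tris(benzyloxy)-3-[(1R)-1-(decalinyl)-3-methylbut-3-en-1-yl]benzaldehyde F3. Its aldehyde is masked in the flask as the α-amino alkoxide with lithium N,N,N′-trimethylethylenediamide, and a second lithiation and DMF quench give the dialdehyde, 2,4,6-tris(benzyloxy)-5-[(1R)-1-(decalinyl)-3-methylbut-3-en-1-yl]benzene-1,3-dicarbaldehyde F4. Hydrogenation (H2, Pd/C, EtOAc, monitored to spare the aldehydes) then saturates the alkene and removes the three benzyl groups. The route is rejoined at 32.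

**Step 16.** The axial aldehyde may epimerise at C1 to its equatorial isomer under the basic conditions, and the hindered carbonyl may olefinate slowly. The fallback is an aldol–dehydration sequence. Setting out from 21, the lithium enolate of acetone (LDA, acetone, THF, −78 °C) adds irreversibly at low temperature to give the β-hydroxy ketone, 4-hydroxy-4-(decalinyl)butan-2-one F5. Mesylation and elimination (MsCl, Et3N; then DBU) give the (E)-enone. The route is rejoined at 22.

## Further compounds

F1 | step 10 | methyl (1R,4aR,6S,8aS)-4-(tert-butyldimethylsilyloxy)-8a-methyl-6-[2-(triethylsilyloxy)propan-2-yl]-1,2,4a,5,6,7,8,8a-octahydronaphthalene-1-carboxylate (cis-fused C5 epimer of 16) | COC(=O)[C@@H]1CC=C(O[Si](C)(C)C(C)(C)C)[C@@H]2C[C@@H](C(C)(C)O[Si](CC)(CC)CC)CC[C@]12C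
F2 | step 10 | methyl (1R,4aR,6S,8aS)-8a-methyl-4-oxo-6-[2-(triethylsilyloxy)propan-2-yl]decahydronaphthalene-1-carboxylate (cis-fused C5 epimer of 17) | COC(=O)[C@@H]1CCC(=O)[C@@H]2C[C@@H](C(C)(C)O[Si](CC)(CC)CC)CC[C@]12C
F0 | step 18 | none | none
F3 | step 21 | 2,4,6-tris(benzyloxy)-3-[(1R)-1-[(1S,4R,4aS,6S,8aR)-4,8a-dimethyl-4-(triethylsilyloxy)-6-[2-(triethylsilyloxy)propan-2-yl]decahydronaphthalen-1-yl]-3-methylbut-3-en-1-yl]benzaldehyde | CC(=C)C[C@@H](c3c(OCc4ccccc4)c(C=O)c(OCc4ccccc4)cc3OCc3ccccc3)[C@@H]1CC[C@@](C)(O[Si](CC)(CC)CC)[C@H]2C[C@@H](C(C)(C)O[Si](CC)(CC)CC)CC[C@]12C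
F4 | step 21 | 2,4,6-tris(benzyloxy)-5-[(1R)-1-[(1S,4R,4aS,6S,8aR)-4,8a-dimethyl-4-(triethylsilyloxy)-6-[2-(triethylsilyloxy)propan-2-yl]decahydronaphthalen-1-yl]-3-methylbut-3-en-1-yl]benzene-1,3-dicarbaldehyde | CC(=C)C[C@@H](c3c(OCc4ccccc4)c(C=O)c(OCc4ccccc4)c(C=O)c3OCc3ccccc3)[C@@H]1CC[C@@](C)(O[Si](CC)(CC)CC)[C@H]2C[C@@H](C(C)(C)O[Si](CC)(CC)CC)CC[C@]12C
F5 | step 16 | 4-hydroxy-4-[(1R,4R,4aS,6S,8aR)-4,8a-dimethyl-4-(triethylsilyloxy)-6-[2-(triethylsilyloxy)propan-2-yl]decahydronaphthalen-1-yl]butan-2-one (carbinol epimers) | CC(=O)CC(O)[C@@H]1CC[C@@](C)(O[Si](CC)(CC)CC)[C@H]2C[C@@H](C(C)(C)O[Si](CC)(CC)CC)CC[C@]12C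
A1 | alternative 1 | (4S)-2-(1-ethoxyethenyl)-1-methyl-4-(prop-1-en-2-yl)cyclohex-1-ene | C=C(OCC)C1=C(C)CC[C@H](C(C)=C)C1
A2 | alternative 1 | 5-methylhex-1-en-3-one | C=CC(=O)CC(C)C
A3 | alternative 1 | bicyclic enol ether with the C1 isovaleryl group and angular methyl | CC(C)CC(=O)[C@@H]1CCC(OCC)=C2C[C@@H](C(C)=C)CC[C@]12C
A4 | alternative 2 | C9′-bound triisopropylsiloxyalkyne on the bis-silylated eudesmane | CC(C)C[C@@H](C#CO[Si](C(C)C)(C(C)C)C(C)C)[C@@H]1CC[C@@](C)(O[Si](CC)(CC)CC)[C@H]2C[C@@H](C(C)(C)O[Si](CC)(CC)CC)CC[C@]12C
A5 | alternative 2 | 3-(benzyloxy)cyclobut-2-en-1-one | O=C1C=C(OCc2ccccc2)C1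
A6 | alternative 2 | 2-alkyl-5-benzyloxy-3-triisopropylsiloxyphenol carrying the protected eudesmane | CC(C)C[C@@H](c1c(O)cc(OCc2ccccc2)cc1O[Si](C(C)C)(C(C)C)C(C)C)[C@@H]1CC[C@@](C)(O[Si](CC)(CC)CC)[C@H]2C[C@@H](C(C)(C)O[Si](CC)(CC)CC)CC[C@]12C
A7 | alternative 3 | methyl 4-[6-(benzyloxymethyl)-3-oxocyclohex-1-en-1-yl]-2-methylidenebutanoate | c1ccccc1COC[C@@H]1CCC(=O)C=C1CCC(=C)C(=O)OC
A8 | alternative 3 | trans-decal-4-one with angular methyl and equatorial C7 ester | c1ccccc1COC[C@@H]1CCC(=O)[C@H]2C[C@@H](C(=O)OC)CC[C@]12C
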